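**Assumption:** the target has no stereocentre or other stereogenic element (it is achiral), so no asymmetric step is needed.

## Retrosynthetic overview

1. Target 12 ⇒ quinone annulation (C3–C1′ bond, then furan C2–O closure with loss of NH3) of aminochromone 11 with chromene-quinone 5.
2. 11 ⇒ C–B oxidation of boronate 10 ⇒ key radical step: photo-Fries acyl shift (C4–C4a bond) of aryl cyanoacetate 9, then phenol-to-nitrile closure of the pyranone.
3. 9 ⇒ sterically controlled Ir C–H borylation of ester 8 ⇒ chromanol 6 + cyanoacetic acid 7. The ester masks O1, steers boron to the future C5 and carries C2–C4.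
4. 5 (Fremy radical oxidation) and 6 (hydrogenation) both ⇒ chromenol 4 ⇒ dienone 3 ⇒ cyclohexane-1,3-dione 1 + prenal 2.
5. Ring order: both dimethylpyrans (step 1) → arenes (aromatisation) → B-ring quinone → pyranone C ring → furan last.

## Route

**Step 1**
Reactants: 1 cyclohexane-1,3-dione; 2 3-methylbut-2-enal (prenal)
Product: 3, 2,2-dimethyl-2,6,7,8-tetrahydro-5H-chromen-5-one
Conditions: EDDA (10 mol %), MeOH, 50 °C
Reagents that add atoms: none
Why: Knoevenagel condensation followed by 6π-oxa-electrocyclisation (formal [3+3] annulation) of the cyclic 1,3-dione with the enal gives the 2,2-dimethyl-2H-pyran-fused enone.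

**Step 2**
Reactants: 3
Product: 4, 2,2-dimethyl-2H-chromen-5-ol
Conditions: LDA, THF, −78 °C; PhSeCl; then 30% H2O2, pyridine, CH2Cl2, 0 °C → rt
Reagents that add atoms: none
Why: Kinetic α′-enolate selenenylation and selenoxide syn-elimination give a dienone that tautomerises to the phenol (dehydrogenative aromatisation) without touching the pyran alkene.

**Step 3**
Reactants: 4
Product: 5, 2,2-dimethyl-2H-chromene-5,8-dione
Conditions: (KSO3)2NO (2.2 equiv), aq. KH2PO4, acetone/H2O, 0 °C → rt
Reagents that add atoms: Fremy's salt, [K+].[K+].[O-]S(=O)(=O)N([O])S(=O)(=O)[O-]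
Why: Teuber oxidation: the nitroxyl radical abstracts the phenolic hydrogen and a second radical couples at the free para carbon (C8), collapsing to the p-quinone and installing the third B-ring oxygen.

**Step 4**
Reactants: 4
Product: 6, 2,2-dimethylchroman-5-ol (3,4-dihydro-2H-chromen-5-ol)
Conditions: H2 (1 atm), 10% Pd/C, EtOAc, rt
Reagents that add atoms: none
Why: Heterogeneous hydrogenation saturates only the styrene-type C3=C4 bond, giving the chroman needed for the A-ring half.

**Step 5**
Reactants: 6; 7 cyanoacetic acid
Product: 8, 2,2-dimethylchroman-5-yl 2-cyanoacetate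
Conditions: EDC·HCl, DMAP (5 mol %), CH2Cl2, 0 °C → rt
Reagents that add atoms: none
Why: Steglich-type carbodiimide esterification of the single phenol; the ester later serves as protecting group, steric director and acyl source.

**Step 6**
Reactants: 8
Product: 9, 2,2-dimethyl-7-(4,4,5,5-tetramethyl-1,3,2-dioxaborolan-2-yl)chroman-5-yl 2-cyanoacetate
Conditions: [Ir(OMe)(cod)]2 (1.5 mol %), dtbpy (3 mol %), B2pin2 (0.7 equiv), MTBE, 60 °C
Reagents that add atoms: bis(pinacolato)diboron, CC1(C)OB(OC1(C)C)B1OC(C)(C)C(C)(C)O1
Why: Ishiyama–Miyaura–Hartwig C–H borylation is sterically controlled, so in this 1,2,3-trisubstituted arene only C7–H (no ortho substituent) reacts, while the ester keeps the C5 oxygen masked and the two A-ring oxygens differentiated.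

**Step 7 (key step)**
Reactants: 9
Product: 10, 2-amino-8,8-dimethyl-5-(pinacolboryl)-9,10-dihydro-4H,8H-pyrano[2,3-f]chromen-4-one (chromone numbering: 2-NH2, 5-Bpin, O7–C(CH3)2–CH2–CH2–C8)
Conditions: hν (254 nm, quartz), degassed MeCN, rt; then Et3N (0.2 equiv), EtOH, 60 °C
Reagents that add atoms: none
Why: Photo-Fries rearrangement: excitation homolyses the ArO–C(O) bond to a caged aryloxyl/cyanoacetyl radical pair that recombines at C6, the only free ortho carbon, forming the C4–C4a bond; the liberated phenol then adds to the nitrile (base-catalysed 6-exo-dig) to give the 2-aminochromone with O1 fixed on the pyran-bearing side.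

**Step 8**
Reactants: 10
Product: 11, 2-amino-5-hydroxy-8,8-dimethyl-9,10-dihydro-4H,8H-pyrano[2,3-f]chromen-4-one
Conditions: 30% H2O2, NaHCO3, THF/H2O, 0 °C → rt
Reagents that add atoms: hydrogen peroxide, OO
Why: ipso-Oxidation of the aryl boronate (peroxide attack on boron, 1,2-aryl shift, hydrolysis) reveals the chelated C5 phenol only after O1 is tied up in the pyranone, under conditions that leave the vinylogous amide untouched.

**Step 9**
Reactants: 11; 5 (1.0 equiv)
Product: 12, formosanatin D
Conditions: AcOH, N2, rt → 70 °C
Reagents that add atoms: none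
Why: Proposed new method: the enaminone carbon C3 of 11 adds to C6 of quinone 5 (β to the C8 carbonyl, which is not deactivated as a vinylogous ester by the pyran oxygen), the C5 hydroxyl of the resulting hydroquinone adds to the amidine-like C2 and NH3 is expelled, closing the furan and leaving the former C8 oxygen as the free 5′-phenol; the closest known chemistry is the benzofuran branch of the Nenitzescu reaction and the Craven quinone/cyanoacetate annulation, and no stereocentre is formed.

## Compound list

1 | cyclohexane-1,3-dione | O=C1CCCC(=O)C1 | starting material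
2 | 3-methylbut-2-enal (prenal) | CC(C)=CC=O | starting material
3 | 2,2-dimethyl-2,6,7,8-tetrahydro-5H-chromen-5-one | CC1(C)C=CC2=C(CCCC2=O)O1 | intermediate
4 | 2,2-dimethyl-2H-chromen-5-ol | CC1(C)C=Cc2c(O)cccc2O1 | intermediate
5 | 2,2-dimethyl-2H-chromene-5,8-dione | CC1(C)C=CC2=C(O1)C(=O)C=CC2=O | intermediate
6 | 2,2-dimethylchroman-5-ol | CC1(C)CCc2c(O)cccc2O1 | intermediate
7 | cyanoacetic acid | N#CCC(=O)O | starting material
8 | 2,2-dimethylchroman-5-yl 2-cyanoacetate | CC1(C)CCc2c(OC(=O)CC#N)cccc2O1 | intermediate
9 | 2,2-dimethyl-7-(pinacolboryl)chroman-5-yl 2-cyanoacetate | CC1(C)CCc2c(OC(=O)CC#N)cc(B3OC(C)(C)C(C)(C)O3)cc2O1 | intermediate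
10 | 2-amino-8,8-dimethyl-5-(pinacolboryl)-9,10-dihydro-4H,8H-pyrano[2,3-f]chromen-4-one | NC1=CC(=O)c2c(O1)c3CCC(C)(C)Oc3cc2B2OC(C)(C)C(C)(C)O2 | intermediate
11 | 2-amino-5-hydroxy-8,8-dimethyl-9,10-dihydro-4H,8H-pyrano[2,3-f]chromen-4-one | NC1=CC(=O)c2c(O1)c3CCC(C)(C)Oc3cc2O | intermediate
12 | formosanatin D (5,5′-dihydroxycoumaronochromone with a 2,2-dimethyldihydropyran fused at C7–O/C8 and a 2,2-dimethyl-2H-pyran fused at C3′/C4′–O; achiral) | CC1(C)C=Cc2c(c(O)cc3c2oc2oc4c5c(cc(O)c4c(=O)c23)OC(C)(C)CC5)O1 | target

## Summary

Total steps: 9. Longest linear sequence: 8 (steps 1, 2, 4, 5, 6, 7, 8, 9).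

Steps most likely to fail:

1. **Step 7 (photo-Fries).** Risks are para migration to C8, decarbonylation or simple phenol release from the radical pair, and inner-filter stalling. Fallback: abandon the photochemical acyl shift and boron masking; prepare a 7-O-silyl-2,2-dimethylchroman-5,7-diol and install the cyanoacetyl group by BCl3-directed ortho-acylation with malononitrile, then close to the same aminochromone type.
2. **Step 9 (quinone annulation).** Risks are addition at C7 instead of C6 of the quinone, N-cyclisation to an indole, or closure at C4 giving a coumestan-type product. Fallback: switch to the isoflavone logic: make the o-hydroxyaryl enaminone from the corresponding acetophenone, add it to 5 to give the 2′,5′-dihydroxyisoflavone, and close the C2–O bond by oxidative cyclisation (DDQ).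
3. **Step 6 (C–H borylation of the cyanoacetate).** Risks are catalyst inhibition by the nitrile and side reactions at the acidic CH2. Fallback: reorder the oxygenation: run the photo-Fries/cyclisation on 8 without boron, N-protect the aminochromone, and introduce the C5 hydroxyl by carbonyl-directed Ru(II)-catalysed C–H hydroxylation.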